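**Strategy.** The route rests on cutting ArC2–ArC3 and ArC5–ArC6 of the benzene ring. Its six carbons alternate between carbon substituents (C1' on ArC1, formyl on ArC3 and ArC5) and oxygen (ArC2, ArC4, ArC6). That is the imprint of a malonyl unit whose two carbonyl carbons are bonded to the flanking CH2 carbons of a 3-oxoglutarate. One double C-acylation therefore closes the arene and puts ester groups on the future formyl carbons, which spares any late formylation of a hexasubstituted ring. Its precursor is a 2-substituted malonate carrying C1' and the intact 11-silyloxyguai-5-ene with all five stereocentres, activated as the diphenyl ester to offset neopentyl-type hindrance.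

Key step: step 4

Remark: atoms are numbered as in guaiane (C1–C15), C1' is the benzylic carbon and ArC1–ArC6 are the ring carbons; 2 and 4 are taken to be purchasable.

**Step 1**
Reactants: 1 3-methylbutanal; 2 diphenyl malonate
Product: 3 diphenyl 2-(3-methylbutylidene)propanedioate
Conditions: TiCl4, pyridine, THF, 0 °C → rt
Reagents that add atoms: none
Why: A TiCl4/pyridine Knoevenagel condensation joins aldehyde and active methylene through a titanium enolate without exposing the aryl esters to a nucleophilic amine; no stereocentre is formed.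

**Step 2**
Reactants: 3 diphenyl 2-(3-methylbutylidene)propanedioate; 4 (−)-α-gurjunene
Product: 6 diphenyl 2-[(1S)-1-[(1R,4R,7R,10R)-11-hydroxyguai-5-en-4-yl]-3-methylbutyl]propanedioate, via tertiary chloride 5 (not isolated)
Conditions: TiCl4, 2,6-di-tert-butylpyridine, CH2Cl2, −78 °C; then AgNO3, 2,6-lutidine, acetone–H2O, 0 °C → rt
Reagents that add atoms: water, O
Why: Proposed new method: TiCl4 chelates the 1,3-diester of 3 and makes C1' strongly electrophilic; the tetrasubstituted C4=C5 bond of 4, made unusually nucleophilic by the adjacent cyclopropane, should attack through C4, the C5 cyclopropylcarbinyl cation should open by cleavage of C6–C11 (strain release, tertiary homoallyl cation) and be captured by chloride to give 5, and silver-assisted SN1 hydrolysis, helped by the C5=C6 bond, should then give 6; the closest known reaction types are the Hosomi–Sakurai conjugate allylation of alkylidene malonates, Lewis-acid ene-type additions of alkenes to alkylidene 1,3-dicarbonyl compounds, and Prins reactions of 2-carene that open the cyclopropane in the same homoallylic sense; C4 should be set by attack on the convex face of the folded hydroazulene (the face of H-1, opposite to C7–C10 of the seven-membered ring), C1' by an open synclinal transition state in which the isobutyl group points away from C5 and the C1'–H lies over the cyclopentene, any C1' epimer being removed by chromatography at this stage; C1, C7 and C10 are not touched.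

**Step 3**
Reactants: 6 diphenyl 2-[(1S)-1-[(1R,4R,7R,10R)-11-hydroxyguai-5-en-4-yl]-3-methylbutyl]propanedioate
Product: 7 diphenyl 2-[(1S)-1-[(1R,4R,7R,10R)-11-(triethylsilyloxy)guai-5-en-4-yl]-3-methylbutyl]propanedioate
Conditions: TESOTf, 2,6-lutidine, CH2Cl2, −78 → 0 °C
Reagents that add atoms: triethylsilyl trifluoromethanesulfonate, CC[Si](CC)(CC)OS(=O)(=O)C(F)(F)F
Why: Silyl triflate with a hindered pyridine base silylates a tertiary alcohol without touching the malonate C–H or the aryl esters, and the ether keeps the hydroxyl out of the acyl-transfer chemistry of step 4.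

**Step 4**
Reactants: 7 diphenyl 2-[(1S)-1-[(1R,4R,7R,10R)-11-(triethylsilyloxy)guai-5-en-4-yl]-3-methylbutyl]propanedioate; 8 dimethyl 3-oxopentanedioate
Product: 10 dimethyl 5-[(1R)-1-[(1R,4R,7R,10R)-11-(triethylsilyloxy)guai-5-en-4-yl]-3-methylbutyl]-2,4,6-trihydroxybenzene-1,3-dicarboxylate, via open-chain monoacylated triester 9 (not isolated)
Conditions: NaH (3 equiv), THF, 0 → 65 °C; AcOH
Reagents that add atoms: none
Why: The sodium enolate of 8 should attack one aryl ester of 7 through its C2 carbon (Claisen C-acylation; phenoxide leaves far more readily than methoxide, which also opens the elimination–addition channel typical of aryl malonates and so spares a crowded tetrahedral intermediate) to give 9, after which the other methylene carbon attacks the remaining aryl ester carbonyl and threefold enolisation gives the phenoxide of 10. The closest known reaction type is the base-mediated cyclocondensation of malonic diesters with dialkyl 3-oxoglutarates to 2,4,6-trihydroxyisophthalates, together with cyclocondensations of diaryl malonates with 1,3-dinucleophiles. The one ring formed, the benzene ring, closes in a 6-exo-trig mode (enolate carbon onto an ester carbonyl whose C=O stays outside the ring). No stereocentre is created, and C1' cannot epimerise because its hydrogen is not acidic. The step needs C- rather than O-acylation in both events and cross- rather than self-condensation of 8: O-acylated isomers (enol esters, a 2-pyranone) remain reversible while phenoxide is present, whereas closure at carbon ends in an aromatic phenoxide that leaves every equilibrium, and the aryl ester is the best acyl donor in the flask.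

**Step 5**
Reactants: 10 dimethyl 5-[(1R)-1-[(1R,4R,7R,10R)-11-(triethylsilyloxy)guai-5-en-4-yl]-3-methylbutyl]-2,4,6-trihydroxybenzene-1,3-dicarboxylate
Product: 11 dimethyl 5-[(1R)-1-[(1R,4R,7R,10R)-11-(triethylsilyloxy)guai-5-en-4-yl]-3-methylbutyl]-2,4,6-tris(methoxymethoxy)benzene-1,3-dicarboxylate
Conditions: MOMCl, NaH, DMF, 0 °C → rt
Reagents that add atoms: chloromethyl methyl ether, COCCl
Why: Williamson O-alkylation of the three phenoxides with a small, hard electrophile masks the phenols, so that hydride reduction cannot expel benzylic oxygen through an o-quinone methide, and the acetals can later be removed under much milder conditions than methyl ethers.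

**Step 6**
Reactants: 11 dimethyl 5-[(1R)-1-[(1R,4R,7R,10R)-11-(triethylsilyloxy)guai-5-en-4-yl]-3-methylbutyl]-2,4,6-tris(methoxymethoxy)benzene-1,3-dicarboxylate
Product: 12 [5-[(1R)-1-[(1R,4R,7R,10R)-11-(triethylsilyloxy)guai-5-en-4-yl]-3-methylbutyl]-2,4,6-tris(methoxymethoxy)-1,3-phenylene]dimethanol
Conditions: LiAlH4, THF, 0 °C → rt
Reagents that add atoms: none
Why: Hydride reduction takes both aryl esters to benzylic alcohols, while the acetals, the silyl ether and the trisubstituted alkene are inert to LiAlH4.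

**Step 7**
Reactants: 12 [5-[(1R)-1-[(1R,4R,7R,10R)-11-(triethylsilyloxy)guai-5-en-4-yl]-3-methylbutyl]-2,4,6-tris(methoxymethoxy)-1,3-phenylene]dimethanol
Product: 13 5-[(1R)-1-[(1R,4R,7R,10R)-11-(triethylsilyloxy)guai-5-en-4-yl]-3-methylbutyl]-2,4,6-tris(methoxymethoxy)benzene-1,3-dicarbaldehyde
Conditions: MnO2, CH2Cl2, rt
Reagents that add atoms: none
Why: Activated MnO2 oxidises electron-rich benzylic alcohols to aldehydes under neutral conditions and does not go further.

**Step 8**
Reactants: 13 5-[(1R)-1-[(1R,4R,7R,10R)-11-(triethylsilyloxy)guai-5-en-4-yl]-3-methylbutyl]-2,4,6-tris(methoxymethoxy)benzene-1,3-dicarbaldehyde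
Product: 14 5-[(1R)-1-[(1R,4R,7R,10R)-11-hydroxyguai-5-en-4-yl]-3-methylbutyl]-2,4,6-trihydroxybenzene-1,3-dicarbaldehyde
Conditions: 2 M aq. HCl, THF, rt
Reagents that add atoms: none
Why: Dilute acid hydrolyses the three aryl methoxymethyl acetals (assisted by the neighbouring formyl groups) and the triethylsilyl ether in one operation at room temperature, where the tertiary alcohol and the C5=C6 bond should persist.

**Compound list**
1 | 3-methylbutanal | CC(C)CC=O | starting material
2 | diphenyl malonate | O=C(CC(=O)Oc1ccccc1)Oc1ccccc1 | starting material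
3 | diphenyl 2-(3-methylbutylidene)propanedioate | CC(C)CC=C(C(=O)Oc1ccccc1)C(=O)Oc1ccccc1 | intermediate
4 | (−)-α-gurjunene | C[C@@H]1CC[C@@H]2[C@@H](C2(C)C)C3=C(C)CC[C@H]13 | starting material
5 | diphenyl 2-[(1S)-1-[(1R,4R,7R,10R)-11-chloroguai-5-en-4-yl]-3-methylbutyl]propanedioate (formed in the flask, not isolated) | CC(C)C[C@@H](C(C(=O)Oc1ccccc1)C(=O)Oc1ccccc1)[C@@]1(C)CC[C@H]2C1=C[C@H](C(C)(C)Cl)CC[C@H]2C | intermediate
6 | diphenyl 2-[(1S)-1-[(1R,4R,7R,10R)-11-hydroxyguai-5-en-4-yl]-3-methylbutyl]propanedioate | CC(C)C[C@@H](C(C(=O)Oc1ccccc1)C(=O)Oc1ccccc1)[C@@]1(C)CC[C@H]2C1=C[C@H](C(C)(C)O)CC[C@H]2C | intermediate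
7 | diphenyl 2-[(1S)-1-[(1R,4R,7R,10R)-11-(triethylsilyloxy)guai-5-en-4-yl]-3-methylbutyl]propanedioate | CC(C)C[C@@H](C(C(=O)Oc1ccccc1)C(=O)Oc1ccccc1)[C@@]1(C)CC[C@H]2C1=C[C@H](C(C)(C)O[Si](CC)(CC)CC)CC[C@H]2C | intermediate
8 | dimethyl 3-oxopentanedioate | COC(=O)CC(=O)CC(=O)OC | starting material
9 | dimethyl 2-[3-oxo-3-phenoxy-2-(C1' unit of 7)propanoyl]-3-oxopentanedioate, mixture of enol forms and epimers at the two new CH centres (formed in the flask, not isolated) | CC(C)C[C@@H](C(C(=O)Oc1ccccc1)C(=O)C(C(=O)OC)C(=O)CC(=O)OC)[C@@]1(C)CC[C@H]2C1=C[C@H](C(C)(C)O[Si](CC)(CC)CC)CC[C@H]2C | intermediate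
10 | dimethyl 5-[(1R)-1-[(1R,4R,7R,10R)-11-(triethylsilyloxy)guai-5-en-4-yl]-3-methylbutyl]-2,4,6-trihydroxybenzene-1,3-dicarboxylate | CC(C)C[C@@H](c1c(O)c(C(=O)OC)c(O)c(C(=O)OC)c1O)[C@@]1(C)CC[C@H]2C1=C[C@H](C(C)(C)O[Si](CC)(CC)CC)CC[C@H]2C | intermediate
11 | dimethyl 5-[(1R)-1-[(1R,4R,7R,10R)-11-(triethylsilyloxy)guai-5-en-4-yl]-3-methylbutyl]-2,4,6-tris(methoxymethoxy)benzene-1,3-dicarboxylate | CC(C)C[C@@H](c1c(OCOC)c(C(=O)OC)c(OCOC)c(C(=O)OC)c1OCOC)[C@@]1(C)CC[C@H]2C1=C[C@H](C(C)(C)O[Si](CC)(CC)CC)CC[C@H]2C | intermediate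
12 | [5-[(1R)-1-[(1R,4R,7R,10R)-11-(triethylsilyloxy)guai-5-en-4-yl]-3-methylbutyl]-2,4,6-tris(methoxymethoxy)-1,3-phenylene]dimethanol | CC(C)C[C@@H](c1c(OCOC)c(CO)c(OCOC)c(CO)c1OCOC)[C@@]1(C)CC[C@H]2C1=C[C@H](C(C)(C)O[Si](CC)(CC)CC)CC[C@H]2C | intermediate
13 | 5-[(1R)-1-[(1R,4R,7R,10R)-11-(triethylsilyloxy)guai-5-en-4-yl]-3-methylbutyl]-2,4,6-tris(methoxymethoxy)benzene-1,3-dicarbaldehyde | CC(C)C[C@@H](c1c(OCOC)c(C=O)c(OCOC)c(C=O)c1OCOC)[C@@]1(C)CC[C@H]2C1=C[C@H](C(C)(C)O[Si](CC)(CC)CC)CC[C@H]2C | intermediate
14 | 5-[(1R)-1-[(1R,4R,7R,10R)-11-hydroxyguai-5-en-4-yl]-3-methylbutyl]-2,4,6-trihydroxybenzene-1,3-dicarbaldehyde | CC(C)C[C@@H](c1c(O)c(C=O)c(O)c(C=O)c1O)[C@@]1(C)CC[C@H]2C1=C[C@H](C(C)(C)O)CC[C@H]2C | target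

**Step count.** Total: 8 steps. Longest linear sequence: 8 steps (1 → 14); 4 enters at step 2 and 8 at step 4.

**Steps most likely to fail**

Step 2. The cyclopropylcarbinyl cation may lose the proton at C1 (an ene-type outcome that keeps the cyclopropane) instead of opening, 4 may isomerise under the Lewis acid, the crowded alkene may not reach the β-branched acceptor, or the attack may show poor facial selectivity at C1'. The fallback uses known reaction types, sets out from 4 and returns at 5, and builds C1' in two stages. A Prins-type hydroxymethylation of 4 (paraformaldehyde, Me2AlCl, CH2Cl2, −78 → 0 °C), in which the small electrophile should enter C4 on the same convex face with the same ring opening and chloride capture, should give (11-chloroguai-5-en-4-yl)methanol F1. Dess–Martin periodinane (NaHCO3, CH2Cl2) should give 11-chloroguai-5-ene-4-carbaldehyde F2. TiCl4/pyridine Knoevenagel condensation with 2 should give diphenyl 2-[(11-chloroguai-5-en-4-yl)methylidene]propanedioate F3. Conjugate addition of isobutylmagnesium bromide with CuBr·SMe2 (THF, −78 °C) should then give 5: with the C15 methyl eclipsing the acceptor double bond, the reagent is expected to enter anti to the bulkier C5 branch, which sets C1' as required. Compound 5 is hydrolysed as in step 2.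

Step 4. Acyl transfer may stop at oxygen, the hindered malonate may react more slowly than 8 condenses with itself, or the second closure may stall. The fallback sets out from 7 and 8 and returns at 10, accepting closure through oxygen first. Heating 7 and 8 with Et3N in toluene at 80 °C, without a metal enolate, should give the isolable methyl 4-hydroxy-6-(2-methoxy-2-oxoethyl)-2-oxo-3-(C1' unit)-2H-pyran-5-carboxylate F4 by C-acylation followed by lactonisation. Mg(OMe)2 in MeOH at reflux should then open the lactone and re-close the chain by Claisen condensation of the side-chain methylene onto the liberated ester. This pyranone-to-phloroglucinol ring transformation gives 10.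

Step 8. Acid may dehydrate the tertiary alcohol or add a phenol across C5=C6 before all four protecting groups are gone. The fallback sets out from 10 and returns at 14, replacing the acetals by allyl ethers so that no acid is needed. Allyl bromide and K2CO3 in DMF should give the tris(allyl ether) diester F5. LiAlH4 in THF should give the diol F6, and MnO2 in CH2Cl2 the silylated dialdehyde F7. TBAF in THF should remove the silyl group to give the 11-hydroxy tris(allyl ether) dialdehyde F8. Pd(PPh3)4 with K2CO3 in MeOH should then transfer the three allyl groups to methanol and give 14.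

**Further compounds**
F1 | step 2 | (11-chloroguai-5-en-4-yl)methanol, stereocentres at C1, C4, C7 and C10 as drawn for 14 (CH2OH on C4 cis to H-1) | OC[C@@]1(C)CC[C@H]2C1=C[C@H](C(C)(C)Cl)CC[C@H]2C
F2 | step 2 | 11-chloroguai-5-ene-4-carbaldehyde, stereocentres as in F1 | O=C[C@@]1(C)CC[C@H]2C1=C[C@H](C(C)(C)Cl)CC[C@H]2C
F3 | step 2 | diphenyl 2-[(11-chloroguai-5-en-4-yl)methylidene]propanedioate, stereocentres as in F1 | O=C(Oc1ccccc1)C(=C[C@@]1(C)CC[C@H]2C1=C[C@H](C(C)(C)Cl)CC[C@H]2C)C(=O)Oc1ccccc1
F4 | step 4 | methyl 4-hydroxy-6-(2-methoxy-2-oxoethyl)-2-oxo-3-[1-[11-(triethylsilyloxy)guai-5-en-4-yl]-3-methylbutyl]-2H-pyran-5-carboxylate, side-chain stereocentres as in 7 | CC(C)C[C@@H](c1c(O)c(C(=O)OC)c(CC(=O)OC)oc1=O)[C@@]1(C)CC[C@H]2C1=C[C@H](C(C)(C)O[Si](CC)(CC)CC)CC[C@H]2C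
F5 | step 8 | dimethyl 2,4,6-tris(allyloxy)-5-[(1R)-1-[(1R,4R,7R,10R)-11-(triethylsilyloxy)guai-5-en-4-yl]-3-methylbutyl]benzene-1,3-dicarboxylate | CC(C)C[C@@H](c1c(OCC=C)c(C(=O)OC)c(OCC=C)c(C(=O)OC)c1OCC=C)[C@@]1(C)CC[C@H]2C1=C[C@H](C(C)(C)O[Si](CC)(CC)CC)CC[C@H]2C
F6 | step 8 | [2,4,6-tris(allyloxy)-5-[(1R)-1-[(1R,4R,7R,10R)-11-(triethylsilyloxy)guai-5-en-4-yl]-3-methylbutyl]-1,3-phenylene]dimethanol | CC(C)C[C@@H](c1c(OCC=C)c(CO)c(OCC=C)c(CO)c1OCC=C)[C@@]1(C)CC[C@H]2C1=C[C@H](C(C)(C)O[Si](CC)(CC)CC)CC[C@H]2C
F7 | step 8 | 2,4,6-tris(allyloxy)-5-[(1R)-1-[(1R,4R,7R,10R)-11-(triethylsilyloxy)guai-5-en-4-yl]-3-methylbutyl]benzene-1,3-dicarbaldehyde | CC(C)C[C@@H](c1c(OCC=C)c(C=O)c(OCC=C)c(C=O)c1OCC=C)[C@@]1(C)CC[C@H]2C1=C[C@H](C(C)(C)O[Si](CC)(CC)CC)CC[C@H]2C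
F8 | step 8 | 2,4,6-tris(allyloxy)-5-[(1R)-1-[(1R,4R,7R,10R)-11-hydroxyguai-5-en-4-yl]-3-methylbutyl]benzene-1,3-dicarbaldehyde | CC(C)C[C@@H](c1c(OCC=C)c(C=O)c(OCC=C)c(C=O)c1OCC=C)[C@@]1(C)CC[C@H]2C1=C[C@H](C(C)(C)O)CC[C@H]2C
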